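## The problem

The target is a 2,3,4,7-tetrahydrooxepine (ring atoms O1, C2, C3, C4, C5=C6, C7) whose only stereocentre, the fully substituted C2, carries the ring oxygen, a carboxylic acid and a 2-(2,5-dihydroxyphenyl)-2-oxoethyl arm, while C6 bears a five-carbon chain whose trisubstituted (E)-alkene ends in an allylic ester of (E)-4-hydroxycinnamic acid. Because C2 is remote from every other stereogenic element, its (R) configuration cannot be relayed from anything else and has to come from an absolute, catalyst-controlled C–C bond formation on a trigonal C2; once set it bears no hydrogen and is inert as long as the C2–O bond is never reopened. The ring is a seven-membered ether closed onto a hindered tertiary oxygen that is flanked by an ester, a poor setting for SN2 etherification, and its alkene must sit at C5=C6 and not at C6=C7. The array O1–C2–CH2–C(=O)Ar is a β-alkoxy ketone: base can expel O1 by β-elimination, after which the ortho-phenol can add back to give a chromanone. Before the ring exists the same array is an aldol, open to retro-aldol cleavage and, once the remote carboxyl is activated, to δ-lactonisation. The hydroquinone is easily oxidised, and the allylic coumarate is cleaved by hydroxide, ionised by zerovalent palladium and reduced by hydrogenation, so the last steps have to be close to neutral. The enabling feature is the O1–C7 bond, which joins the tertiary oxygen to a methylene next to C6, the carbon that carries both the side chain and the ring double bond. With a ketone at C6, the unit O1–C7H2–C6(=O) is the retron of a carbenoid O–H insertion of a diazomethyl ketone, and the same ketone is the handle for the C5=C6 alkene and the side chain.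

## Retrosynthesis

**28 to 27.** No skeletal bond is cut. The two aryl O–Si bonds and the 2-(trimethylsilyl)ethyl ester of 27 fall in one fluoride operation. The neighbouring choice, methyl ethers on the hydroquinone and a methyl ester at C2, would end in an oxidative demethylation through an acylquinone and a hydroxide hydrolysis beside the coumarate. Silicon-based groups are removed by attack at silicon, remote from the hindered C2 carbonyl and without acyl substitution. The forward step must be mild enough not to start β-elimination of O1.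

**27 to 25 and 26.** The side-chain ester C–O bond is cut. The coumarate cannot be carried earlier, because an allylic ester would be ionised by zerovalent palladium in the coupling step. The cut removes nine carbons and leaves commercial acid 26. The forward reaction has to esterify a primary allylic alcohol beside a free phenol and without base, which points to a Mitsunobu reaction.

**25 to 24.** The aryl ketone is returned to its dioxolane and the allylic alcohol to its silyl ether. Both masks are needed for the base and palladium steps that precede, and both fall in one acid step going forward.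

**24 to 19 and 23.** The bond from C6 to the first side-chain carbon is cut. The neighbouring option, carbonyl addition to a C6 ketone and dehydration, gives no control between C5=C6, C6=C7 and an exocyclic alkene. A cross-coupling puts the double bond where the enol triflate of 19 is. Alkylzinc 23 comes from bromide 22, from alcohol 21, from prenyl-type bromide 20 by an allylic oxidation that sets the (E) geometry. The forward reaction is an sp2–sp3 Negishi coupling that must outrun β-hydride elimination.

**19 to 17.** The enol triflate is traced to the C6 ketone of 17. The forward step needs deprotonation at C5 and not at C7. The ketal and the absence of α-hydrogens on the ester leave 17 with only one enolisable carbonyl.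

**17 to 16 (key).** O1–C7 is cut. C2–O1 cannot be cut without reopening the stereocentre. A C–C closure such as metathesis at C5=C6 would first require intermolecular etherification of the tertiary hydroxyl. A Williamson closure at C7 would need base on an aldol-type alkoxide. Carbenoid insertion is neutral and leaves exactly the ketone that the next two steps use. Precursor 16 is acyclic and holds C2 to C7 in one chain. The forward step must favour O–H over C–H insertion.

**16 to 15, 13 and 11.** The diazomethyl ketone comes from acid 13 by acylation of a silyl diazomethane (C6–C7 bond), and the acid from the terminal alkene of 11 by oxidative cleavage. The tertiary oxygen stays silylated in 15 until the diazoketone exists, because a free δ-hydroxyl would lactonise onto the activated carboxyl. The step 15 to 16 is then a selective desilylation.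

**11 to 10 to 6 and 9.** The ketal goes back to ketone 10, and the C2–Cα bond is cut to α-keto ester 6 and enol silane 9. This is the only stereogenic step. Compared with alkylation of a chiral glycolate equivalent, which needs auxiliary steps, the catalytic Mukaiyama aldol makes the tetrasubstituted carbinol directly, with both arms in place and the tertiary oxygen already silylated. It requires two-point binding of 6 to a chiral Lewis acid, which a 1,2-dicarbonyl compound provides.

**6 to 3 and 5; 3 to 1 and 2; 9 to 8 to 7.** Keto ester 6 comes from oxalate 3 and Grignard reagent 5 (from bromide 4). Oxalate 3 comes from 1 and two equivalents of 2, so that the fluoride-labile ester is present from the start. Enol silane 9 comes from ketone 8, the bis-silyl ether of commercial 7.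

## Roads not taken

**Alternative 1:** The cut falls on the C6–side-chain bond and on C4–C5. A copper-catalysed anti-carbomagnesiation would give the (Z)-diol A1 in one flask from the side-chain Grignard reagent A2, the magnesium alkoxide of propargyl alcohol A3 and ethylene oxide A4, with C4 cis to C7.
- Merits: three cheap components, and the position and geometry of the ring alkene and the side chain are settled unambiguously. On this point it is better than the chosen plan, which needs a regioselective enolisation and a cross-coupling to reach the same alkene.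
- Weak points: A1 holds only C3 to C7. The C2 stereocentre would still have to be built by a C2–C3 alkylation with a homoallylic electrophile prone to elimination. The two primary hydroxyls must be differentiated. O1–C7 would then be closed by displacement at allylic C7 with the hindered tertiary alkoxide, under base, on an aldol array that can cleave and with SN2′ competition.
- Comparison: the chosen plan sets against the cleaner alkene a catalytic asymmetric construction of C2 with all ring carbons attached, and a neutral ring closure.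

**Alternative 2:** The cut falls on the Cα–C(ketone) bond and on C2–C3. Conjugate addition of the lithium derivative of dithiane A7 to the methylene dioxolanone A6, then alkylation of the resulting enolate with iodide A8 anti to the tert-butyl group, would give dioxolanone A5.
- Merits: C2 is set by well-understood substrate control without a chiral catalyst. The acid and the tertiary oxygen are masked together, and the ketone arrives already masked. In reliability of the stereochemical outcome and in avoiding a separate ketalisation this road is at least equal to the chosen aldol.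
- Weak points: a hindered aryl dithiane anion must add to a polymerisable acceptor. The hindered enolate must be alkylated by a β-alkoxy iodide that eliminates easily. A5 holds only C3 to C5 of the ring, so C6, C7, the trisubstituted alkene, the side chain and the ether closure all remain. The dithiane must later be removed by thiophilic or oxidative reagents beside alkenes and an electron-rich arene, and sulfur is a poor companion for rhodium or palladium.
- Comparison: the chosen plan offers two steps to an intermediate with every ring carbon, and a ketone at C6 that serves ring closure, alkene and side chain alike.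

**Alternative 3:** The cut falls on C6–C7. A strong Lewis acid would ionise the alkoxymethyl ether of the (Z)-vinylsilane A10 to an O1=C7H2 oxocarbenium ion, which the silicon-bearing C6 attacks with loss of silicon to give the complete tetrahydrooxepine A9.
- Merits: ring closure, alkene position and side chain are delivered in one step with no regiochemical question. In directness after cyclisation this road is better than the chosen plan, which needs triflation and coupling.
- Weak points: A10 requires alkoxymethylation of the same hindered tertiary hydroxyl. It also requires a stereodefined trisubstituted vinylsilane that already carries the whole side chain, which means a long linear sequence before the key step. The Lewis acid meets an unmasked β-alkoxy aryl ketone, an electron-rich arene and a second trisubstituted alkene that can compete as π-nucleophile. The methyl ethers and esters of A9 leave an endgame of demethylation and hydrolysis that the coumarate and the β-alkoxy ketone tolerate poorly.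
- Comparison: the chosen plan sets against it a short catalytic route to the cyclisation substrate, a neutral ring closure and an endgame that touches only silicon.

Key step: step 10

Assumption: the sense of induction in step 5 is taken from the square-planar chelate of an α-keto ester on divalent copper, in which the (S,S)-bis(oxazoline) exposes the Si face; the (R,R)-ligand is therefore specified for (R)-C2.

## Route

Step 1
Reactants: 1 oxalyl chloride; 2 2-(trimethylsilyl)ethanol
Product: 3 bis[2-(trimethylsilyl)ethyl] oxalate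
Conditions: 2 (2.1 equiv), pyridine (2.2 equiv), CH2Cl2, 0 °C to rt
Reagents that add atoms: 2-(trimethylsilyl)ethanol (second equivalent of 2), C[Si](C)(C)CCO
Why: Acylation of a primary alcohol by an acid chloride; each of the two acyl chloride groups of 1 takes up one molecule of 2, so two equivalents of the alcohol end up in the symmetrical diester, which introduces the fluoride-labile ester group at the outset.

Step 2
Reactants: 4 5-bromopent-1-ene; 3 bis[2-(trimethylsilyl)ethyl] oxalate
Product: 6 2-(trimethylsilyl)ethyl 2-oxohept-6-enoate, via pent-4-enylmagnesium bromide 5 (not isolated)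
Conditions: Mg, THF, rt; then inverse addition to 3 (excess), THF/Et2O, −78 °C
Reagents that add atoms: none
Why: Grignard formation and monoaddition to a dialkyl oxalate; the magnesium-chelated tetrahedral adduct survives at −78 °C until work-up, so the α-keto ester is not attacked a second time.

Step 3
Reactants: 7 2′,5′-dihydroxyacetophenone
Product: 8 1-[2,5-bis(tert-butyldimethylsilyloxy)phenyl]ethanone
Conditions: TBSCl, imidazole, DMF, 40 °C
Reagents that add atoms: tert-butyldimethylsilyl chloride, CC(C)(C)[Si](C)(C)Cl
Why: Silylation of both phenols; the hydrogen-bonded ortho phenol needs DMF and mild warming, and the aryl silyl ethers resist acid and the organometallic steps but fall to fluoride at the end.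

Step 4
Reactants: 8 1-[2,5-bis(tert-butyldimethylsilyloxy)phenyl]ethanone
Product: 9 {1-[2,5-bis(tert-butyldimethylsilyloxy)phenyl]ethenyloxy}trimethylsilane
Conditions: TMSOTf, Et3N, CH2Cl2, 0 °C
Reagents that add atoms: trimethylsilyl triflate, C[Si](C)(C)OS(=O)(=O)C(F)(F)F
Why: Soft enolisation and O-silylation; the methyl ketone has one enolisable position and gives a single enol silane.

Step 5
Reactants: 6 2-(trimethylsilyl)ethyl 2-oxohept-6-enoate; 9 {1-[2,5-bis(tert-butyldimethylsilyloxy)phenyl]ethenyloxy}trimethylsilane
Product: 10 2-(trimethylsilyl)ethyl (2R)-2-{2-[2,5-bis(tert-butyldimethylsilyloxy)phenyl]-2-oxoethyl}-2-(trimethylsilyloxy)hept-6-enoate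
Conditions: Cu(OTf)2 (10 mol%), 2,2′-(propane-2,2-diyl)bis[(4R)-4-tert-butyl-4,5-dihydro-1,3-oxazole] (11 mol%), THF, −78 °C; non-acidic work-up (silica filtration)
Reagents that add atoms: none
Why: Catalytic enantioselective Mukaiyama aldol; the keto ester chelates the square-planar divalent copper–bis(oxazoline) complex through both carbonyls, the tert-butyl groups of the (R,R)-ligand block the Si face, and attack on the Re face sets (R)-C2, with the silyl group transferred to the tertiary oxygen and kept as its protection.

Step 6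
Reactants: 10 2-(trimethylsilyl)ethyl (2R)-2-{2-[2,5-bis(tert-butyldimethylsilyloxy)phenyl]-2-oxoethyl}-2-(trimethylsilyloxy)hept-6-enoate
Product: 11 2-(trimethylsilyl)ethyl (2R)-2-({2-[2,5-bis(tert-butyldimethylsilyloxy)phenyl]-1,3-dioxolan-2-yl}methyl)-2-(trimethylsilyloxy)hept-6-enoate
Conditions: TMSOCH2CH2OTMS, TMSOTf (5 mol%), CH2Cl2, −78 to −20 °C; pyridine quench
Reagents that add atoms: 1,2-bis(trimethylsilyloxy)ethane, C[Si](C)(C)OCCO[Si](C)(C)C
Why: Silyl-triflate-catalysed ketalisation under aprotic low-temperature conditions, driven by formation of hexamethyldisiloxane; the silylated tertiary oxygen blocks retro-aldol and dehydration, and the aryl silyl ethers and the ester are inert.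

Step 7
Reactants: 11 2-(trimethylsilyl)ethyl (2R)-2-({2-[2,5-bis(tert-butyldimethylsilyloxy)phenyl]-1,3-dioxolan-2-yl}methyl)-2-(trimethylsilyloxy)hept-6-enoate
Product: 13 (5R)-5-({2-[2,5-bis(tert-butyldimethylsilyloxy)phenyl]-1,3-dioxolan-2-yl}methyl)-6-oxo-6-[2-(trimethylsilyl)ethoxy]-5-(trimethylsilyloxy)hexanoic acid, via 6-oxohexanoate aldehyde 12 (not isolated)
Conditions: O3 (dosed to the end point), MeCN/H2O 9:1, 0 °C; then NaClO2, NaH2PO4, 0 °C to rt
Reagents that add atoms: ozone, [O-][O+]=O; sodium chlorite, [Na+].[O-]Cl=O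
Why: Ozonolysis in aqueous acetonitrile, where water intercepts the carbonyl oxide to give the aldehyde directly, followed in the same flask by Pinnick-type chlorite oxidation with the hydrogen peroxide formed acting as hypochlorite scavenger; the monosubstituted alkene consumes ozone faster than the silyloxyarene.

Step 8
Reactants: 13 (5R)-5-({2-[2,5-bis(tert-butyldimethylsilyloxy)phenyl]-1,3-dioxolan-2-yl}methyl)-6-oxo-6-[2-(trimethylsilyl)ethoxy]-5-(trimethylsilyloxy)hexanoic acid
Product: 15 2-(trimethylsilyl)ethyl (2R)-2-({2-[2,5-bis(tert-butyldimethylsilyloxy)phenyl]-1,3-dioxolan-2-yl}methyl)-7-diazo-6-oxo-2-(trimethylsilyloxy)heptanoate, via mixed isobutyl carbonic anhydride 14 (not isolated)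
Conditions: i-BuOCOCl, N-methylmorpholine, THF, −15 °C; then TMSCHN2, MeCN, 0 °C to rt
Reagents that add atoms: (trimethylsilyl)diazomethane, C[Si](C)(C)C=[N+]=[N-]
Why: Arndt–Eistert-type acylation of a silyl diazomethane by a mixed anhydride, the carbon-bound silyl group being lost on acylation and work-up; the tertiary oxygen is silylated, so the activated carboxyl cannot close a δ-lactone.

Step 9
Reactants: 15 2-(trimethylsilyl)ethyl (2R)-2-({2-[2,5-bis(tert-butyldimethylsilyloxy)phenyl]-1,3-dioxolan-2-yl}methyl)-7-diazo-6-oxo-2-(trimethylsilyloxy)heptanoate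
Product: 16 2-(trimethylsilyl)ethyl (2R)-2-({2-[2,5-bis(tert-butyldimethylsilyloxy)phenyl]-1,3-dioxolan-2-yl}methyl)-7-diazo-2-hydroxy-6-oxoheptanoate
Conditions: Et3N·3HF, THF, 0 °C to rt; NaHCO3 work-up
Reagents that add atoms: none
Why: Fluoride-mediated cleavage of a trimethylsilyl alkyl ether; the weakly acidic amine–HF reagent removes the small alkyl silyl group much faster than the bulkier aryl tert-butyldimethylsilyl ethers (which need basic fluoride), is too weak an acid to protonate the diazoketone quickly, and leaves the silylethyl ester and the dioxolane untouched.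

Step 10
Reactants: 16 2-(trimethylsilyl)ethyl (2R)-2-({2-[2,5-bis(tert-butyldimethylsilyloxy)phenyl]-1,3-dioxolan-2-yl}methyl)-7-diazo-2-hydroxy-6-oxoheptanoate
Product: 17 2-(trimethylsilyl)ethyl (2R)-2-({2-[2,5-bis(tert-butyldimethylsilyloxy)phenyl]-1,3-dioxolan-2-yl}methyl)-6-oxooxepane-2-carboxylate
Conditions: Rh2(OAc)4 (2 mol%), CH2Cl2, slow addition at high dilution, 40 °C
Reagents that add atoms: none
Why: Rh2(OAc)4 expels N2 from the diazoketone to give an electrophilic rhodium carbenoid at C7; the C2 hydroxyl oxygen attacks it to form an oxonium ylide, and a proton shift with release of the catalyst completes the O–H insertion, forming O1–C7 and leaving the ketone at C6. The closest known reaction type is the Rh2(OAc)4-catalysed intramolecular O–H insertion of ω-hydroxy α-diazoketones and α-diazo-β-keto esters, which gives 3-oxotetrahydrofurans, 3-oxotetrahydropyrans and oxepan-3-ones. The single ring closed, the oxepane, forms by attack of oxygen on the carbenoid carbon with the rhodium–carbon bond outside the ring, a 7-exo closure, and the geminal substitution at C2 favours the folded conformer. No stereocentre is created; C2 bears no hydrogen and keeps its (R) configuration because the medium is neutral and the aryl ketone is masked, so neither retro-aldol nor β-elimination can start. The step needs O–H insertion to beat 1,5 C–H insertion at C3, carbenoid dimerisation and ylide formation at other oxygens. O–H insertion is the fastest reaction of such carbenoids, the C3–H bonds lie next to the oxygenated quaternary carbon and are deactivated, the ester and ketal oxygens could only close eight- and nine-membered rings, and slow addition keeps the diazo concentration low.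

Step 11
Reactants: 17 2-(trimethylsilyl)ethyl (2R)-2-({2-[2,5-bis(tert-butyldimethylsilyloxy)phenyl]-1,3-dioxolan-2-yl}methyl)-6-oxooxepane-2-carboxylate
Product: 19 2-(trimethylsilyl)ethyl (2R)-2-({2-[2,5-bis(tert-butyldimethylsilyloxy)phenyl]-1,3-dioxolan-2-yl}methyl)-6-(trifluoromethylsulfonyloxy)-2,3,4,7-tetrahydrooxepine-2-carboxylate, via lithium enolate 18 (not isolated)
Conditions: LiN(i-Pr)2, THF, −78 °C; then N-(5-chloropyridin-2-yl)bis(trifluoromethanesulfonyl)imide, −78 to −40 °C; NH4Cl quench
Reagents that add atoms: N-(5-chloropyridin-2-yl)bis(trifluoromethanesulfonyl)imide, FC(F)(F)S(=O)(=O)N(c1ccc(Cl)cn1)S(=O)(=O)C(F)(F)F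
Why: Kinetic enolisation and O-triflation; the amide base removes a C5 proton in preference to C7, whose carbanion is destabilised by the lone pairs of the attached oxygen (the regiochemistry known for tetrahydropyran-3-one), the reactive triflimide traps the enolate before it equilibrates, and the ester (no α-hydrogen) and the ketal offer no other acidic site.

Step 12
Reactants: 20 5-bromo-2-methylpent-2-ene
Product: 21 (2E)-5-bromo-2-methylpent-2-en-1-ol
Conditions: SeO2 (cat.), t-BuOOH, CH2Cl2, rt
Reagents that add atoms: tert-butyl hydroperoxide, CC(C)(C)OO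
Why: Riley-type allylic oxidation; the ene reaction and [2,3]-sigmatropic shift oxidise the methyl group trans to the chain, which fixes the (E) geometry of the side-chain alkene.

Step 13
Reactants: 21 (2E)-5-bromo-2-methylpent-2-en-1-ol
Product: 22 [(2E)-5-bromo-2-methylpent-2-enyloxy](tert-butyl)dimethylsilane
Conditions: TBSCl, imidazole, CH2Cl2, rt
Reagents that add atoms: tert-butyldimethylsilyl chloride, CC(C)(C)[Si](C)(C)Cl
Why: Silylation of a primary alcohol; a silyl ether, unlike an ester, is not ionised by zerovalent palladium at the allylic position.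

Step 14
Reactants: 22 [(2E)-5-bromo-2-methylpent-2-enyloxy](tert-butyl)dimethylsilane; 19 2-(trimethylsilyl)ethyl (2R)-2-({2-[2,5-bis(tert-butyldimethylsilyloxy)phenyl]-1,3-dioxolan-2-yl}methyl)-6-(trifluoromethylsulfonyloxy)-2,3,4,7-tetrahydrooxepine-2-carboxylate
Product: 24 2-(trimethylsilyl)ethyl (2R)-2-({2-[2,5-bis(tert-butyldimethylsilyloxy)phenyl]-1,3-dioxolan-2-yl}methyl)-6-[(3E)-5-(tert-butyldimethylsilyloxy)-4-methylpent-3-enyl]-2,3,4,7-tetrahydrooxepine-2-carboxylate, via alkylzinc bromide 23 (not isolated)
Conditions: Zn dust, I2 (5 mol%), DMA, 70 °C; then 19, Pd(dppf)Cl2 (5 mol%), THF, 50 °C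
Reagents that add atoms: none
Why: Zinc insertion into a primary alkyl bromide and Negishi coupling; the alkenyl triflate adds oxidatively to zerovalent palladium, the primary alkylzinc transmetalates, and the wide-bite-angle dppf ligand favours reductive elimination over β-hydride elimination, so the double bond stays at C5=C6 and the homoallylic alkene keeps its geometry.

Step 15
Reactants: 24 2-(trimethylsilyl)ethyl (2R)-2-({2-[2,5-bis(tert-butyldimethylsilyloxy)phenyl]-1,3-dioxolan-2-yl}methyl)-6-[(3E)-5-(tert-butyldimethylsilyloxy)-4-methylpent-3-enyl]-2,3,4,7-tetrahydrooxepine-2-carboxylate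
Product: 25 2-(trimethylsilyl)ethyl (2R)-2-{2-[2,5-bis(tert-butyldimethylsilyloxy)phenyl]-2-oxoethyl}-6-[(3E)-5-hydroxy-4-methylpent-3-enyl]-2,3,4,7-tetrahydrooxepine-2-carboxylate
Conditions: TsOH·H2O (10 mol%), acetone/H2O 10:1, rt
Reagents that add atoms: water, O
Why: Acid-catalysed ketal hydrolysis and desilylation; the aryl dioxolane ionises easily to a stabilised benzylic oxocarbenium ion and the primary alkyl silyl ether is acid-labile, whereas aryl silyl ethers and the silylethyl ester resist dilute acid.

Step 16
Reactants: 25 2-(trimethylsilyl)ethyl (2R)-2-{2-[2,5-bis(tert-butyldimethylsilyloxy)phenyl]-2-oxoethyl}-6-[(3E)-5-hydroxy-4-methylpent-3-enyl]-2,3,4,7-tetrahydrooxepine-2-carboxylate; 26 (E)-4-hydroxycinnamic acid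
Product: 27 2-(trimethylsilyl)ethyl (2R)-2-{2-[2,5-bis(tert-butyldimethylsilyloxy)phenyl]-2-oxoethyl}-6-[(3E)-5-{[(2E)-3-(4-hydroxyphenyl)prop-2-enoyl]oxy}-4-methylpent-3-enyl]-2,3,4,7-tetrahydrooxepine-2-carboxylate
Conditions: PPh3, DIAD, THF, 0 °C to rt
Reagents that add atoms: none
Why: Mitsunobu esterification; the carboxylic acid, far more acidic than the phenol, protonates the betaine and displaces the alkoxyphosphonium group of the primary allylic alcohol directly, so the phenol needs no protection and no base touches the β-alkoxy ketone.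

Step 17
Reactants: 27 2-(trimethylsilyl)ethyl (2R)-2-{2-[2,5-bis(tert-butyldimethylsilyloxy)phenyl]-2-oxoethyl}-6-[(3E)-5-{[(2E)-3-(4-hydroxyphenyl)prop-2-enoyl]oxy}-4-methylpent-3-enyl]-2,3,4,7-tetrahydrooxepine-2-carboxylate
Product: 28 (2R)-2-[2-(2,5-dihydroxyphenyl)-2-oxoethyl]-6-[(3E)-5-{[(2E)-3-(4-hydroxyphenyl)prop-2-enoyl]oxy}-4-methylpent-3-enyl]-2,3,4,7-tetrahydrooxepine-2-carboxylic acid
Conditions: tris(dimethylamino)sulfonium difluorotrimethylsilicate [(Me2N)3S][Me3SiF2], degassed DMF, 0 °C to rt; dilute HCl work-up to pH 4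
Reagents that add atoms: none
Why: Fluoride-induced global desilylation; fluoride attacks silicon only, cleaving both aryl silyl ethers and fragmenting the silylethyl ester to ethene and the hindered carboxylate without acyl substitution, the allylic coumarate is untouched, and the phenoxide formed first lowers the acidity of the CH2 next to the ketone.

## Compound list

1 | oxalyl chloride | ClC(=O)C(=O)Cl | starting material
2 | 2-(trimethylsilyl)ethanol | C[Si](C)(C)CCO | starting material
3 | bis[2-(trimethylsilyl)ethyl] oxalate | C[Si](C)(C)CCOC(=O)C(=O)OCC[Si](C)(C)C | intermediate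
4 | 5-bromopent-1-ene | C=CCCCBr | starting material
5 | pent-4-enylmagnesium bromide | C=CCCC[Mg]Br | intermediate (not isolated)
6 | 2-(trimethylsilyl)ethyl 2-oxohept-6-enoate | C=CCCCC(=O)C(=O)OCC[Si](C)(C)C | intermediate
7 | 2′,5′-dihydroxyacetophenone | CC(=O)c1cc(O)ccc1O | starting material
8 | 1-[2,5-bis(tert-butyldimethylsilyloxy)phenyl]ethanone | CC(=O)c1cc(O[Si](C)(C)C(C)(C)C)ccc1O[Si](C)(C)C(C)(C)C | intermediate
9 | {1-[2,5-bis(tert-butyldimethylsilyloxy)phenyl]ethenyloxy}trimethylsilane | C=C(O[Si](C)(C)C)c1cc(O[Si](C)(C)C(C)(C)C)ccc1O[Si](C)(C)C(C)(C)C | intermediate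
10 | 2-(trimethylsilyl)ethyl (2R)-2-{2-[2,5-bis(tert-butyldimethylsilyloxy)phenyl]-2-oxoethyl}-2-(trimethylsilyloxy)hept-6-enoate | C=CCCC[C@@](O[Si](C)(C)C)(CC(=O)c1cc(O[Si](C)(C)C(C)(C)C)ccc1O[Si](C)(C)C(C)(C)C)C(=O)OCC[Si](C)(C)C | intermediate
11 | 2-(trimethylsilyl)ethyl (2R)-2-({2-[2,5-bis(tert-butyldimethylsilyloxy)phenyl]-1,3-dioxolan-2-yl}methyl)-2-(trimethylsilyloxy)hept-6-enoate | C=CCCC[C@@](O[Si](C)(C)C)(CC1(OCCO1)c2cc(O[Si](C)(C)C(C)(C)C)ccc2O[Si](C)(C)C(C)(C)C)C(=O)OCC[Si](C)(C)C | intermediate
12 | 2-(trimethylsilyl)ethyl (2R)-2-({2-[2,5-bis(tert-butyldimethylsilyloxy)phenyl]-1,3-dioxolan-2-yl}methyl)-6-oxo-2-(trimethylsilyloxy)hexanoate | O=CCCC[C@@](O[Si](C)(C)C)(CC1(OCCO1)c2cc(O[Si](C)(C)C(C)(C)C)ccc2O[Si](C)(C)C(C)(C)C)C(=O)OCC[Si](C)(C)C | intermediate (not isolated)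
13 | (5R)-5-({2-[2,5-bis(tert-butyldimethylsilyloxy)phenyl]-1,3-dioxolan-2-yl}methyl)-6-oxo-6-[2-(trimethylsilyl)ethoxy]-5-(trimethylsilyloxy)hexanoic acid | OC(=O)CCC[C@@](O[Si](C)(C)C)(CC1(OCCO1)c2cc(O[Si](C)(C)C(C)(C)C)ccc2O[Si](C)(C)C(C)(C)C)C(=O)OCC[Si](C)(C)C | intermediate
14 | mixed anhydride of 13 with isobutyl hydrogen carbonate | CC(C)COC(=O)OC(=O)CCC[C@@](O[Si](C)(C)C)(CC1(OCCO1)c2cc(O[Si](C)(C)C(C)(C)C)ccc2O[Si](C)(C)C(C)(C)C)C(=O)OCC[Si](C)(C)C | intermediate (not isolated)
15 | 2-(trimethylsilyl)ethyl (2R)-2-({2-[2,5-bis(tert-butyldimethylsilyloxy)phenyl]-1,3-dioxolan-2-yl}methyl)-7-diazo-6-oxo-2-(trimethylsilyloxy)heptanoate | [N-]=[N+]=CC(=O)CCC[C@@](O[Si](C)(C)C)(CC1(OCCO1)c2cc(O[Si](C)(C)C(C)(C)C)ccc2O[Si](C)(C)C(C)(C)C)C(=O)OCC[Si](C)(C)C | intermediate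
16 | 2-(trimethylsilyl)ethyl (2R)-2-({2-[2,5-bis(tert-butyldimethylsilyloxy)phenyl]-1,3-dioxolan-2-yl}methyl)-7-diazo-2-hydroxy-6-oxoheptanoate | [N-]=[N+]=CC(=O)CCC[C@@](O)(CC1(OCCO1)c2cc(O[Si](C)(C)C(C)(C)C)ccc2O[Si](C)(C)C(C)(C)C)C(=O)OCC[Si](C)(C)C | intermediate
17 | 2-(trimethylsilyl)ethyl (2R)-2-({2-[2,5-bis(tert-butyldimethylsilyloxy)phenyl]-1,3-dioxolan-2-yl}methyl)-6-oxooxepane-2-carboxylate | O=C1CCC[C@@](CC2(OCCO2)c3cc(O[Si](C)(C)C(C)(C)C)ccc3O[Si](C)(C)C(C)(C)C)(C(=O)OCC[Si](C)(C)C)OC1 | intermediate
18 | lithium enolate of 17 (C5=C6, O-lithiated at C6) | [Li]OC1=CCC[C@@](CC2(OCCO2)c3cc(O[Si](C)(C)C(C)(C)C)ccc3O[Si](C)(C)C(C)(C)C)(C(=O)OCC[Si](C)(C)C)OC1 | intermediate (not isolated)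
19 | 2-(trimethylsilyl)ethyl (2R)-2-({2-[2,5-bis(tert-butyldimethylsilyloxy)phenyl]-1,3-dioxolan-2-yl}methyl)-6-(trifluoromethylsulfonyloxy)-2,3,4,7-tetrahydrooxepine-2-carboxylate | O=S(=O)(OC1=CCC[C@@](CC2(OCCO2)c3cc(O[Si](C)(C)C(C)(C)C)ccc3O[Si](C)(C)C(C)(C)C)(C(=O)OCC[Si](C)(C)C)OC1)C(F)(F)F | intermediate
20 | 5-bromo-2-methylpent-2-ene | CC(C)=CCCBr | starting material
21 | (2E)-5-bromo-2-methylpent-2-en-1-ol | C/C(=C\CCBr)CO | intermediate
22 | [(2E)-5-bromo-2-methylpent-2-enyloxy](tert-butyl)dimethylsilane | C/C(=C\CCBr)CO[Si](C)(C)C(C)(C)C | intermediate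
23 | [(3E)-5-(tert-butyldimethylsilyloxy)-4-methylpent-3-enyl]zinc bromide | C/C(=C\CC[Zn]Br)CO[Si](C)(C)C(C)(C)C | intermediate (not isolated)
24 | 2-(trimethylsilyl)ethyl (2R)-2-({2-[2,5-bis(tert-butyldimethylsilyloxy)phenyl]-1,3-dioxolan-2-yl}methyl)-6-[(3E)-5-(tert-butyldimethylsilyloxy)-4-methylpent-3-enyl]-2,3,4,7-tetrahydrooxepine-2-carboxylate | C/C(=C\CCC1=CCC[C@@](CC2(OCCO2)c3cc(O[Si](C)(C)C(C)(C)C)ccc3O[Si](C)(C)C(C)(C)C)(C(=O)OCC[Si](C)(C)C)OC1)CO[Si](C)(C)C(C)(C)C | intermediate
25 | 2-(trimethylsilyl)ethyl (2R)-2-{2-[2,5-bis(tert-butyldimethylsilyloxy)phenyl]-2-oxoethyl}-6-[(3E)-5-hydroxy-4-methylpent-3-enyl]-2,3,4,7-tetrahydrooxepine-2-carboxylate | C/C(=C\CCC1=CCC[C@@](CC(=O)c2cc(O[Si](C)(C)C(C)(C)C)ccc2O[Si](C)(C)C(C)(C)C)(C(=O)OCC[Si](C)(C)C)OC1)CO | intermediate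
26 | (E)-4-hydroxycinnamic acid (p-coumaric acid) | OC(=O)/C=C/c1ccc(O)cc1 | starting material
27 | 2-(trimethylsilyl)ethyl (2R)-2-{2-[2,5-bis(tert-butyldimethylsilyloxy)phenyl]-2-oxoethyl}-6-[(3E)-5-{[(2E)-3-(4-hydroxyphenyl)prop-2-enoyl]oxy}-4-methylpent-3-enyl]-2,3,4,7-tetrahydrooxepine-2-carboxylate | C/C(=C\CCC1=CCC[C@@](CC(=O)c2cc(O[Si](C)(C)C(C)(C)C)ccc2O[Si](C)(C)C(C)(C)C)(C(=O)OCC[Si](C)(C)C)OC1)COC(=O)/C=C/c1ccc(O)cc1 | intermediate
28 | (2R)-2-[2-(2,5-dihydroxyphenyl)-2-oxoethyl]-6-[(3E)-5-{[(2E)-3-(4-hydroxyphenyl)prop-2-enoyl]oxy}-4-methylpent-3-enyl]-2,3,4,7-tetrahydrooxepine-2-carboxylic acid | C/C(=C\CCC1=CCC[C@@](CC(=O)c2cc(O)ccc2O)(C(=O)O)OC1)COC(=O)/C=C/c1ccc(O)cc1 | target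

## Step count and least certain steps

Total step count: 17. Longest linear sequence: 13 steps (steps 1, 2, 5, 6, 7, 8, 9, 10, 11, 14, 15, 16, 17; the branch through steps 3 and 4 is equally long).

**Step 10 (key step).** The seven-membered closure onto a hindered hydroxyl that an adjacent ester makes less nucleophilic may be slow enough for 1,5 C–H insertion at C3, carbenoid dimerisation or insertion into adventitious water to compete. Fallback: from 16, anhydrous HBr in Et2O at −30 °C converts the diazoketone into the bromomethyl ketone F1. AgOTf with 2,6-di-tert-butylpyridine in CH2Cl2 then closes the same O1–C7 bond by base-free displacement at the highly reactive α-keto carbon. This returns to the route at 17.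

**Step 9.** The aryl silyl ethers may be eroded, or the diazo carbon protonated by the HF reagent with loss of nitrogen, because the hindered tertiary silyl ether reacts more slowly than an ordinary trimethylsilyl ether. Fallback: from 10, 1 M HCl in THF hydrolyses only the tertiary trimethylsilyl ether and gives the hydroxy ketone F2. Ketalisation with ethylene glycol, triethyl orthoformate and TsOH gives the hydroxy ketal F3. Wacker oxidation (PdCl2, CuCl, O2, DMF/H2O) gives the methyl ketone F4. Deacylative diazo transfer follows: LiN(SiMe3)2 and 2,2,2-trifluoroethyl trifluoroacetate at −78 °C give the trifluoroacetyl ketone F5, and MsN3, Et3N and H2O in MeCN convert it to the diazoketone. No carboxyl is activated beside the free hydroxyl, so lactonisation cannot occur. This returns to the route at 16.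

**Step 11.** Enolisation may go partly toward C7, because the ring oxygen also acidifies that position inductively, and give the regioisomeric enol triflate. Fallback: from 17, α,β-dehydrogenation with IBX and 4-methoxypyridine N-oxide in DMSO can only take place toward C4–C5, since C7 has no β-carbon, and gives the enone F6. Conjugate reduction with LiBH(s-Bu)3 at −78 °C generates enolate 18 regiospecifically. Trapping with the same triflimide returns to the route at 19.

**Step 14.** Zinc insertion may be incomplete, or β-hydride elimination after transmetalation may give the reduced ring alkene and an isomerised side chain. Fallback: from 22, magnesium in THF gives the Grignard reagent F7. Coupling with 19 under Fe(acac)3 catalysis in THF/NMP at −30 °C, where a hindered ester is tolerated, returns to the route at 24.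

**Step 16.** Competing O-alkylation of the phenol or allylic transposition may lower the selectivity of the esterification. Fallback: from 26, TBSCl (2.2 equiv) and imidazole in DMF give the bis-silylated silyl ester F8, and aqueous AcOH in THF then hydrolyses only the silyl ester and gives the silyl-protected acid F9. Carbodiimide/DMAP (Steglich) esterification with 25 gives the tris-silyl ester F10. The conditions of step 17 remove all three aryl silyl ethers and the silylethyl ester and return to the route at 28.

**Step 17.** Basic fluoride may induce β-elimination of O1 from the unmasked β-alkoxy ketone, followed by re-addition of the ortho-phenoxide, and the hydroquinone dianion may be oxidised by air. Fallback: from 24, camphorsulfonic acid (cat.) in MeOH at 0 °C removes only the primary silyl ether and gives the ketal alcohol F11. Mitsunobu esterification with 26 gives the ketal ester F12. The fluoride step on this compound, whose ketone is still masked and therefore has no acidic methylene, gives the ketal acid F13. TsOH in acetone/H2O then unmasks the ketone under acid, where elimination is not possible, and returns to the route at 28.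

## Further compounds

F1 | step 10 | 2-(trimethylsilyl)ethyl (2R)-2-({2-[2,5-bis(tert-butyldimethylsilyloxy)phenyl]-1,3-dioxolan-2-yl}methyl)-7-bromo-2-hydroxy-6-oxoheptanoate | BrCC(=O)CCC[C@@](O)(CC1(OCCO1)c2cc(O[Si](C)(C)C(C)(C)C)ccc2O[Si](C)(C)C(C)(C)C)C(=O)OCC[Si](C)(C)C
F2 | step 9 | 2-(trimethylsilyl)ethyl (2R)-2-{2-[2,5-bis(tert-butyldimethylsilyloxy)phenyl]-2-oxoethyl}-2-hydroxyhept-6-enoate | C=CCCC[C@@](O)(CC(=O)c1cc(O[Si](C)(C)C(C)(C)C)ccc1O[Si](C)(C)C(C)(C)C)C(=O)OCC[Si](C)(C)C
F3 | step 9 | 2-(trimethylsilyl)ethyl (2R)-2-({2-[2,5-bis(tert-butyldimethylsilyloxy)phenyl]-1,3-dioxolan-2-yl}methyl)-2-hydroxyhept-6-enoate | C=CCCC[C@@](O)(CC1(OCCO1)c2cc(O[Si](C)(C)C(C)(C)C)ccc2O[Si](C)(C)C(C)(C)C)C(=O)OCC[Si](C)(C)C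
F4 | step 9 | 2-(trimethylsilyl)ethyl (2R)-2-({2-[2,5-bis(tert-butyldimethylsilyloxy)phenyl]-1,3-dioxolan-2-yl}methyl)-2-hydroxy-6-oxoheptanoate | CC(=O)CCC[C@@](O)(CC1(OCCO1)c2cc(O[Si](C)(C)C(C)(C)C)ccc2O[Si](C)(C)C(C)(C)C)C(=O)OCC[Si](C)(C)C
F5 | step 9 | 2-(trimethylsilyl)ethyl (2R)-2-({2-[2,5-bis(tert-butyldimethylsilyloxy)phenyl]-1,3-dioxolan-2-yl}methyl)-9,9,9-trifluoro-2-hydroxy-6,8-dioxononanoate | FC(F)(F)C(=O)CC(=O)CCC[C@@](O)(CC1(OCCO1)c2cc(O[Si](C)(C)C(C)(C)C)ccc2O[Si](C)(C)C(C)(C)C)C(=O)OCC[Si](C)(C)C
F6 | step 11 | 2-(trimethylsilyl)ethyl (2R)-2-({2-[2,5-bis(tert-butyldimethylsilyloxy)phenyl]-1,3-dioxolan-2-yl}methyl)-6-oxo-2,3,6,7-tetrahydrooxepine-2-carboxylate (C4=C5 enone) | O=C1C=CC[C@@](CC2(OCCO2)c3cc(O[Si](C)(C)C(C)(C)C)ccc3O[Si](C)(C)C(C)(C)C)(C(=O)OCC[Si](C)(C)C)OC1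
F7 | step 14 | [(3E)-5-(tert-butyldimethylsilyloxy)-4-methylpent-3-enyl]magnesium bromide | C/C(=C\CC[Mg]Br)CO[Si](C)(C)C(C)(C)C
F8 | step 16 | tert-butyldimethylsilyl (2E)-3-[4-(tert-butyldimethylsilyloxy)phenyl]prop-2-enoate | CC(C)(C)[Si](C)(C)OC(=O)/C=C/c1ccc(O[Si](C)(C)C(C)(C)C)cc1
F9 | step 16 | (2E)-3-[4-(tert-butyldimethylsilyloxy)phenyl]prop-2-enoic acid | OC(=O)/C=C/c1ccc(O[Si](C)(C)C(C)(C)C)cc1
F10 | step 16 | 2-(trimethylsilyl)ethyl (2R)-2-{2-[2,5-bis(tert-butyldimethylsilyloxy)phenyl]-2-oxoethyl}-6-[(3E)-5-({(2E)-3-[4-(tert-butyldimethylsilyloxy)phenyl]prop-2-enoyl}oxy)-4-methylpent-3-enyl]-2,3,4,7-tetrahydrooxepine-2-carboxylate | C/C(=C\CCC1=CCC[C@@](CC(=O)c2cc(O[Si](C)(C)C(C)(C)C)ccc2O[Si](C)(C)C(C)(C)C)(C(=O)OCC[Si](C)(C)C)OC1)COC(=O)/C=C/c1ccc(O[Si](C)(C)C(C)(C)C)cc1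
F11 | step 17 | 2-(trimethylsilyl)ethyl (2R)-2-({2-[2,5-bis(tert-butyldimethylsilyloxy)phenyl]-1,3-dioxolan-2-yl}methyl)-6-[(3E)-5-hydroxy-4-methylpent-3-enyl]-2,3,4,7-tetrahydrooxepine-2-carboxylate | C/C(=C\CCC1=CCC[C@@](CC2(OCCO2)c3cc(O[Si](C)(C)C(C)(C)C)ccc3O[Si](C)(C)C(C)(C)C)(C(=O)OCC[Si](C)(C)C)OC1)CO
F12 | step 17 | 2-(trimethylsilyl)ethyl (2R)-2-({2-[2,5-bis(tert-butyldimethylsilyloxy)phenyl]-1,3-dioxolan-2-yl}methyl)-6-[(3E)-5-{[(2E)-3-(4-hydroxyphenyl)prop-2-enoyl]oxy}-4-methylpent-3-enyl]-2,3,4,7-tetrahydrooxepine-2-carboxylate | C/C(=C\CCC1=CCC[C@@](CC2(OCCO2)c3cc(O[Si](C)(C)C(C)(C)C)ccc3O[Si](C)(C)C(C)(C)C)(C(=O)OCC[Si](C)(C)C)OC1)COC(=O)/C=C/c1ccc(O)cc1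
F13 | step 17 | (2R)-2-{[2-(2,5-dihydroxyphenyl)-1,3-dioxolan-2-yl]methyl}-6-[(3E)-5-{[(2E)-3-(4-hydroxyphenyl)prop-2-enoyl]oxy}-4-methylpent-3-enyl]-2,3,4,7-tetrahydrooxepine-2-carboxylic acid | C/C(=C\CCC1=CCC[C@@](CC2(OCCO2)c3cc(O)ccc3O)(C(=O)O)OC1)COC(=O)/C=C/c1ccc(O)cc1
A1 | alternative 1 | (2Z)-2-[(3E)-5-(4-methoxybenzyloxy)-4-methylpent-3-enyl]pent-2-ene-1,5-diol | C/C(=C\CC/C(CO)=C/CCO)COCc1ccc(OC)cc1
A2 | alternative 1 | [(3E)-5-(4-methoxybenzyloxy)-4-methylpent-3-enyl]magnesium bromide | C/C(=C\CC[Mg]Br)COCc1ccc(OC)cc1
A3 | alternative 1 | propargyl alcohol | C#CCO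
A4 | alternative 1 | ethylene oxide | C1CO1
A5 | alternative 2 | (2R)-2-tert-butyl-5-{[2-(2,5-dimethoxyphenyl)-1,3-dithian-2-yl]methyl}-5-[2-(1,3-dioxolan-2-yl)ethyl]-1,3-dioxolan-4-one, C5 alkylated anti to tert-butyl | O1CCOC1CC[C@@]2(CC3(SCCCS3)c4cc(OC)ccc4OC)C(=O)O[C@H](C(C)(C)C)O2
A6 | alternative 2 | (2R)-2-tert-butyl-5-methylene-1,3-dioxolan-4-one | C=C1O[C@@H](C(C)(C)C)OC1=O
A7 | alternative 2 | 2-(2,5-dimethoxyphenyl)-1,3-dithiane | COc1ccc(OC)c(c1)C1SCCCS1
A8 | alternative 2 | 2-(2-iodoethyl)-1,3-dioxolane | ICCC1OCCO1
A9 | alternative 3 | methyl (2R)-2-[2-(2,5-dimethoxyphenyl)-2-oxoethyl]-6-[(3E)-4-methyl-5-(pivaloyloxy)pent-3-enyl]-2,3,4,7-tetrahydrooxepine-2-carboxylate | C/C(=C\CCC1=CCC[C@@](CC(=O)c2cc(OC)ccc2OC)(C(=O)OC)OC1)COC(=O)C(C)(C)C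
A10 | alternative 3 | methyl (2R,5Z,9E)-2-[2-(2,5-dimethoxyphenyl)-2-oxoethyl]-2-[(2-methoxyethoxy)methoxy]-10-methyl-11-(pivaloyloxy)-6-(trimethylsilyl)undeca-5,9-dienoate | C/C(=C\CC/C(=C/CC[C@@](OCOCCOC)(CC(=O)c1cc(OC)ccc1OC)C(=O)OC)[Si](C)(C)C)COC(=O)C(C)(C)C
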